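**Retrosynthetic overview**

1. Numbering: core as 7-oxabicyclo[4.1.0]heptan-2-one (C-1 methyl-bearing epoxide carbon, C-2 ketone, C-3 acyloxy carbon, C-4 side-chain carbon, C-5 CH2, C-6 epoxide CH); side chain C-7 (oxirane carbon), C-8 (ketone) to C-11 (hydroperoxide carbon). The hydroperoxide comes from a singlet-oxygen ene reaction of a prenyl ketone; both ketones come from carbinols at C-2 and C-8, which first direct both epoxidations.
2. The cyclohexane ring, the only carbocycle, is made in one flask from an acyclic aldehyde (C-3 to C-6 with the side-chain skeleton on C-4, C-6 masked as an acetal) and a propanoyl anion equivalent (C-2, C-1, CH3). C-2–C-3 forms by acyl-anion addition and C-1–C-6 by aldol condensation.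
3. Enabling feature: the ring ketone C-2 sits between the oxygen-bearing C-3 (an acyloin) and the epoxide pair C-1/C-6 (an epoxy ketone, i.e. an oxidised enone and so an aldol product). One C-2/C-1/CH3 unit can therefore act first as acyl anion and then as enol toward the chain C-3…C-6.
4. Stereochemistry: C-4 is set by an organocatalytic Michael addition; C-3, the C-2 carbinol and the ring epoxide are relayed from it. C-8 (reagent-controlled allylation) relays the oxirane centre C-7 and is then oxidised away.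
5. Ring order: cyclohexenone (step 7), then the fused epoxide and the side-chain oxirane together (step 11).

Key step: step 7

Remark: the addition in step 7 is taken to follow the Felkin–Anh sense (hydroxyl cis to the side chain); the minor trans alcohol, if formed, would be esterified directly with retention and joins the route at 19.

**Step 1**
Reactants: 1 (E)-but-2-enal; 2 4,4-diethoxybut-1-ene
Product: 3 (E)-5,5-diethoxypent-2-enal
Conditions: second-generation Hoveyda–Grubbs catalyst (3 mol %), CH2Cl2, 40 °C, 1 in excess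
Reagents that add atoms: none
Why: Olefin cross-metathesis of a terminal alkene with an enal should give the E-enal with loss of propene, the acetal being inert to the ruthenium carbene.

**Step 2**
Reactants: 3 (E)-5,5-diethoxypent-2-enal; 4 nitromethane
Product: 5 (3R)-5,5-diethoxy-3-(nitromethyl)pentanal
Conditions: (R)-α,α-diphenylprolinol trimethylsilyl ether (10 mol %), PhCO2H (20 mol %), EtOH, rt
Reagents that add atoms: none
Why: Iminium-catalysed Michael addition of nitromethane, in which the silyloxydiphenylmethyl group shields one face of the E-iminium ion, should set the future C-4, the one ring stereocentre set by a catalyst.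

**Step 3**
Reactants: 5 (3R)-5,5-diethoxy-3-(nitromethyl)pentanal; 6 formaldehyde
Product: 7 (3S)-5,5-diethoxy-2-methylidene-3-(nitromethyl)pentanal
Conditions: 37% aq. HCHO, pyrrolidine (10 mol %), EtCO2H (10 mol %), i-PrOH, 45 °C
Reagents that add atoms: none
Why: Amine-catalysed Mannich condensation and elimination (α-methylenation of an aldehyde) should install the exocyclic methylene; the weakly acidic medium keeps the nitroalkane from forming its nitronate, and the stereocentre is not α to the carbonyl.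

**Step 4**
Reactants: 7 (3S)-5,5-diethoxy-2-methylidene-3-(nitromethyl)pentanal; 8 (+)-B-allyldiisopinocampheylborane (from (−)-α-pinene)
Product: 10 (4R,6S)-8,8-diethoxy-5-methylidene-6-(nitromethyl)oct-1-en-4-ol, via borinate ester 9 (not isolated)
Conditions: Et2O, −78 °C; then HOCH2CH2NH2, rt
Reagents that add atoms: none
Why: Brown allylboration through a closed chair transition state should give the (R)-carbinol at C-8 under reagent control, and the non-oxidative work-up spares the nitro group.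

**Step 5**
Reactants: 10 (4R,6S)-8,8-diethoxy-5-methylidene-6-(nitromethyl)oct-1-en-4-ol
Product: 11 tert-butyl{[(4R,6S)-8,8-diethoxy-5-methylidene-6-(nitromethyl)oct-1-en-4-yl]oxy}diphenylsilane
Conditions: TBDPSCl, imidazole, DMF, rt
Reagents that add atoms: tert-butyl(chloro)diphenylsilane, CC(C)(C)[Si](Cl)(c1ccccc1)c1ccccc1
Why: Silylation gives an acid-stable ether that keeps the C-8 oxygen out of steps 7 and 8.

**Step 6**
Reactants: 11 tert-butyl{[(4R,6S)-8,8-diethoxy-5-methylidene-6-(nitromethyl)oct-1-en-4-yl]oxy}diphenylsilane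
Product: 13 (2S,4R)-4-[(tert-butyldiphenylsilyl)oxy]-2-(2,2-diethoxyethyl)-3-methylidenehept-6-enal, via sodium nitronate 12 (not isolated)
Conditions: NaOMe, MeOH, 0 °C; then aq. TiCl3, NH4OAc (pH 5–6), THF, 0 °C to rt
Reagents that add atoms: water, O
Why: Reductive Nef reaction, in which trivalent titanium reduces the nitronate to an imine that hydrolyses near neutral pH, should release the aldehyde without loss of acetal or silyl ether; it is used at once because its α-stereocentre is allylic.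

**Step 7**
Reactants: 13 (2S,4R)-4-[(tert-butyldiphenylsilyl)oxy]-2-(2,2-diethoxyethyl)-3-methylidenehept-6-enal; 14 ethyl prop-1-enyl ether
Product: 17 (5S,6R)-5-{(3R)-3-[(tert-butyldiphenylsilyl)oxy]hexa-1,5-dien-2-yl}-6-hydroxy-2-methylcyclohex-2-en-1-one, via enol ether adduct 15 (not isolated), via keto aldehyde 16 (not isolated)
Conditions: 14, t-BuLi, THF, −78 to 0 °C; CeCl3, −78 °C; 13, −78 °C; then 1 M aq. HCl, THF, rt to 40 °C
Reagents that add atoms: water, O
Why: The α-ethoxyvinyl cerium reagent (a propanoyl anion equivalent made from 14 by α-lithiation and transmetalation) adds to the aldehyde of 13 to form C-2–C-3; aqueous acid then hydrolyses the enol ether to the ethyl ketone and the acetal to the aldehyde (16), the ketone enol closes C-1–C-6 by intramolecular aldol addition, and dehydration gives the conjugated enone. The closest known chemistry is the addition of lithiated enol ethers to aldehydes with hydrolysis to acyloins, joined to the acid-mediated cyclodehydration of a 1,5-keto aldehyde as in the second stage of a Robinson annulation. The ring is closed in the 6-(enolendo)-exo-trig mode. The new stereocentre C-3 is controlled by C-4 in the Felkin–Anh sense (alkenyl group as the large substituent, anti to the nucleophile), which should place the hydroxyl cis to the side chain. The step needs the two aldehyde-level carbons to be told apart, which the acetal at C-6 secures, and its regiochemistry is built in because only the ethyl-side enol can reach the aldehyde through a six-membered transition state; the low basicity of the cerium reagent protects the allylic α-stereogenic aldehyde from enolisation, and the silyl ether keeps the C-8 oxygen from forming an acetal with the liberated aldehyde.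

**Step 8**
Reactants: 17 (5S,6R)-5-{(3R)-3-[(tert-butyldiphenylsilyl)oxy]hexa-1,5-dien-2-yl}-6-hydroxy-2-methylcyclohex-2-en-1-one; 18 3-methylbutanoic acid
Product: 19 (1S,6S)-6-{(3R)-3-[(tert-butyldiphenylsilyl)oxy]hexa-1,5-dien-2-yl}-3-methyl-2-oxocyclohex-3-en-1-yl 3-methylbutanoate
Conditions: PPh3, DIAD, toluene, 0 °C to rt
Reagents that add atoms: none
Why: Mitsunobu esterification, an SN2 displacement of the oxyphosphonium group at the carbonyl-activated carbinol carbon with the carboxylate entering anti to the side chain, should install the ester with inversion at C-3 (cis to trans).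

**Step 9**
Reactants: 19 (1S,6S)-6-{(3R)-3-[(tert-butyldiphenylsilyl)oxy]hexa-1,5-dien-2-yl}-3-methyl-2-oxocyclohex-3-en-1-yl 3-methylbutanoate
Product: 20 (1S,6S)-6-[(3R)-3-hydroxyhexa-1,5-dien-2-yl]-3-methyl-2-oxocyclohex-3-en-1-yl 3-methylbutanoate
Conditions: TBAF, AcOH, THF, rt
Reagents that add atoms: none
Why: Fluoride-mediated desilylation, buffered with acetic acid so that the α-acyloxy ketone is neither epimerised nor cleaved, should free the C-8 carbinol.

**Step 10**
Reactants: 20 (1S,6S)-6-[(3R)-3-hydroxyhexa-1,5-dien-2-yl]-3-methyl-2-oxocyclohex-3-en-1-yl 3-methylbutanoate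
Product: 21 (1S,2S,6S)-2-hydroxy-6-[(3R)-3-hydroxyhexa-1,5-dien-2-yl]-3-methylcyclohex-3-en-1-yl 3-methylbutanoate
Conditions: NaBH4, CeCl3·7H2O, MeOH, −78 °C
Reagents that add atoms: none
Why: Luche 1,2-reduction by axial hydride attack on the half-chair with the C-3 and C-4 substituents pseudo-equatorial should give the pseudo-equatorial C-2 carbinol, cis to the side chain and trans to the ester.

**Step 11**
Reactants: 21 (1S,2S,6S)-2-hydroxy-6-[(3R)-3-hydroxyhexa-1,5-dien-2-yl]-3-methylcyclohex-3-en-1-yl 3-methylbutanoate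
Product: 22 (1R,2R,3S,4R,6S)-2-hydroxy-4-{(2S)-2-[(1R)-1-hydroxybut-3-en-1-yl]oxiran-2-yl}-1-methyl-7-oxabicyclo[4.1.0]heptan-3-yl 3-methylbutanoate
Conditions: VO(acac)2 (5 mol %), t-BuOOH, CH2Cl2, 0 °C to rt
Reagents that add atoms: tert-butyl hydroperoxide, CC(C)(C)OO
Why: Hydroxyl-directed epoxidation by a vanadium alkylperoxide bound to each allylic alcohol should attack the ring alkene syn to the C-2 hydroxyl (epoxide cis to the side chain) and the 1,1-disubstituted alkene in the erythro sense imposed by A(1,2) strain, so that the (R)-carbinol C-8 sets the (S)-oxirane carbon C-7, while the terminal homoallylic alkene reacts far more slowly.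

**Step 12**
Reactants: 22 (1R,2R,3S,4R,6S)-2-hydroxy-4-{(2S)-2-[(1R)-1-hydroxybut-3-en-1-yl]oxiran-2-yl}-1-methyl-7-oxabicyclo[4.1.0]heptan-3-yl 3-methylbutanoate; 23 2-methylbut-2-ene
Product: 24 (1R,2R,3S,4R,6S)-2-hydroxy-4-{(2S)-2-[(1R)-1-hydroxy-4-methylpent-3-en-1-yl]oxiran-2-yl}-1-methyl-7-oxabicyclo[4.1.0]heptan-3-yl 3-methylbutanoate
Conditions: second-generation Grubbs catalyst (5 mol %), CH2Cl2, 40 °C, 23 in excess
Reagents that add atoms: none
Why: Olefin cross-metathesis of the monosubstituted alkene with 2-methylbut-2-ene should turn allyl into prenyl with loss of propene, the epoxides, hydroxyls and ester being tolerated.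

**Step 13**
Reactants: 24 (1R,2R,3S,4R,6S)-2-hydroxy-4-{(2S)-2-[(1R)-1-hydroxy-4-methylpent-3-en-1-yl]oxiran-2-yl}-1-methyl-7-oxabicyclo[4.1.0]heptan-3-yl 3-methylbutanoate
Product: 25 (1S,3S,4R,6S)-1-methyl-4-[(2S)-2-(4-methylpent-3-enoyl)oxiran-2-yl]-2-oxo-7-oxabicyclo[4.1.0]heptan-3-yl 3-methylbutanoate
Conditions: Dess–Martin periodinane, pyridine, CH2Cl2, 0 °C to rt
Reagents that add atoms: none
Why: Dess–Martin oxidation of both secondary carbinols under buffered, non-basic conditions should give the two α,β-epoxy ketones without conjugating the β,γ-alkene or epimerising C-3.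

**Step 14**
Reactants: 25 (1S,3S,4R,6S)-1-methyl-4-[(2S)-2-(4-methylpent-3-enoyl)oxiran-2-yl]-2-oxo-7-oxabicyclo[4.1.0]heptan-3-yl 3-methylbutanoate
Product: 26 (1S,3S,4R,6S)-4-{(2S)-2-[(2E)-4-hydroperoxy-4-methylpent-2-enoyl]oxiran-2-yl}-1-methyl-2-oxo-7-oxabicyclo[4.1.0]heptan-3-yl 3-methylbutanoate
Conditions: O2, hν (visible light), tetraphenylporphyrin (cat.), CH2Cl2, −20 °C; no reductive work-up
Reagents that add atoms: dioxygen, O=O
Why: Schenck ene reaction, in which singlet oxygen bonds to C-11 and abstracts a hydrogen from the carbonyl-activated C-9 methylene on the more substituted side of the alkene, should move the double bond into conjugation as the E-alkene and give the tertiary hydroperoxide.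

**Compound list**

1 | (E)-but-2-enal | C/C=C/C=O | starting material
2 | 4,4-diethoxybut-1-ene | C=CCC(OCC)OCC | starting material
3 | (E)-5,5-diethoxypent-2-enal | O=C/C=C/CC(OCC)OCC | intermediate
4 | nitromethane | C[N+](=O)[O-] | starting material
5 | (3R)-5,5-diethoxy-3-(nitromethyl)pentanal | O=CC[C@@H](C[N+](=O)[O-])CC(OCC)OCC | intermediate
6 | formaldehyde | C=O | starting material
7 | (3S)-5,5-diethoxy-2-methylidene-3-(nitromethyl)pentanal | O=CC(=C)[C@@H](C[N+](=O)[O-])CC(OCC)OCC | intermediate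
8 | (+)-B-allyldiisopinocampheylborane | C=CCB([C@H]1C[C@H]2C[C@@H]([C@@H]1C)C2(C)C)[C@H]1C[C@H]2C[C@@H]([C@@H]1C)C2(C)C | starting material
9 | (4R,6S)-8,8-diethoxy-5-methylidene-6-(nitromethyl)oct-1-en-4-yl diisopinocampheylborinate | C=CC[C@@H](OB([C@H]1C[C@H]2C[C@@H]([C@@H]1C)C2(C)C)[C@H]3C[C@H]4C[C@@H]([C@@H]3C)C4(C)C)C(=C)[C@@H](C[N+](=O)[O-])CC(OCC)OCC | intermediate
10 | (4R,6S)-8,8-diethoxy-5-methylidene-6-(nitromethyl)oct-1-en-4-ol | C=CC[C@@H](O)C(=C)[C@@H](C[N+](=O)[O-])CC(OCC)OCC | intermediate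
11 | tert-butyl{[(4R,6S)-8,8-diethoxy-5-methylidene-6-(nitromethyl)oct-1-en-4-yl]oxy}diphenylsilane | C=CC[C@@H](O[Si](c1ccccc1)(c2ccccc2)C(C)(C)C)C(=C)[C@@H](C[N+](=O)[O-])CC(OCC)OCC | intermediate
12 | sodium nitronate of 11 | C=CC[C@@H](O[Si](c1ccccc1)(c2ccccc2)C(C)(C)C)C(=C)[C@@H](C=[N+]([O-])[O-])CC(OCC)OCC.[Na+] | intermediate
13 | (2S,4R)-4-[(tert-butyldiphenylsilyl)oxy]-2-(2,2-diethoxyethyl)-3-methylidenehept-6-enal | C=CC[C@@H](O[Si](c1ccccc1)(c2ccccc2)C(C)(C)C)C(=C)[C@@H](C=O)CC(OCC)OCC | intermediate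
14 | ethyl prop-1-enyl ether (cis/trans mixture) | CCOC=CC | starting material
15 | (4R,5S,7R)-7-[(tert-butyldiphenylsilyl)oxy]-5-(2,2-diethoxyethyl)-3-ethoxy-6-methylidenedeca-2,9-dien-4-ol | CCOC(=CC)[C@H](O)[C@@H](CC(OCC)OCC)C(=C)[C@H](O[Si](c1ccccc1)(c2ccccc2)C(C)(C)C)CC=C | intermediate
16 | (3S,4R)-3-{(3R)-3-[(tert-butyldiphenylsilyl)oxy]hexa-1,5-dien-2-yl}-4-hydroxy-5-oxoheptanal | CCC(=O)[C@H](O)[C@@H](CC=O)C(=C)[C@H](O[Si](c1ccccc1)(c2ccccc2)C(C)(C)C)CC=C | intermediate
17 | (5S,6R)-5-{(3R)-3-[(tert-butyldiphenylsilyl)oxy]hexa-1,5-dien-2-yl}-6-hydroxy-2-methylcyclohex-2-en-1-one | O[C@H]1C(=O)C(C)=CC[C@H]1C(=C)[C@H](O[Si](c2ccccc2)(c3ccccc3)C(C)(C)C)CC=C | intermediate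
18 | 3-methylbutanoic acid | CC(C)CC(=O)O | starting material
19 | (1S,6S)-6-{(3R)-3-[(tert-butyldiphenylsilyl)oxy]hexa-1,5-dien-2-yl}-3-methyl-2-oxocyclohex-3-en-1-yl 3-methylbutanoate | CC(C)CC(=O)O[C@@H]1C(=O)C(C)=CC[C@H]1C(=C)[C@H](O[Si](c2ccccc2)(c3ccccc3)C(C)(C)C)CC=C | intermediate
20 | (1S,6S)-6-[(3R)-3-hydroxyhexa-1,5-dien-2-yl]-3-methyl-2-oxocyclohex-3-en-1-yl 3-methylbutanoate | CC(C)CC(=O)O[C@@H]1C(=O)C(C)=CC[C@H]1C(=C)[C@H](O)CC=C | intermediate
21 | (1S,2S,6S)-2-hydroxy-6-[(3R)-3-hydroxyhexa-1,5-dien-2-yl]-3-methylcyclohex-3-en-1-yl 3-methylbutanoate | CC(C)CC(=O)O[C@@H]1[C@@H](O)C(C)=CC[C@H]1C(=C)[C@H](O)CC=C | intermediate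
22 | (1R,2R,3S,4R,6S)-2-hydroxy-4-{(2S)-2-[(1R)-1-hydroxybut-3-en-1-yl]oxiran-2-yl}-1-methyl-7-oxabicyclo[4.1.0]heptan-3-yl 3-methylbutanoate | CC(C)CC(=O)O[C@@H]1[C@@H](O)[C@@]2(C)O[C@H]2C[C@H]1[C@@]1([C@H](O)CC=C)CO1 | intermediate
23 | 2-methylbut-2-ene | CC=C(C)C | starting material
24 | (1R,2R,3S,4R,6S)-2-hydroxy-4-{(2S)-2-[(1R)-1-hydroxy-4-methylpent-3-en-1-yl]oxiran-2-yl}-1-methyl-7-oxabicyclo[4.1.0]heptan-3-yl 3-methylbutanoate | CC(C)CC(=O)O[C@@H]1[C@@H](O)[C@@]2(C)O[C@H]2C[C@H]1[C@@]1([C@H](O)CC=C(C)C)CO1 | intermediate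
25 | (1S,3S,4R,6S)-1-methyl-4-[(2S)-2-(4-methylpent-3-enoyl)oxiran-2-yl]-2-oxo-7-oxabicyclo[4.1.0]heptan-3-yl 3-methylbutanoate | CC(C)CC(=O)O[C@@H]1C(=O)[C@@]2(C)O[C@H]2C[C@H]1[C@@]1(C(=O)CC=C(C)C)CO1 | intermediate
26 | (1S,3S,4R,6S)-4-{(2S)-2-[(2E)-4-hydroperoxy-4-methylpent-2-enoyl]oxiran-2-yl}-1-methyl-2-oxo-7-oxabicyclo[4.1.0]heptan-3-yl 3-methylbutanoate | CC(C)CC(=O)O[C@@H]1C(=O)[C@@]2(C)O[C@H]2C[C@H]1[C@@]1(C(=O)/C=C/C(C)(C)OO)CO1 | target

**Totals and risks**

Total step count: 14. Longest linear sequence: 14 steps (1 and 2 to 26).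

Steps most likely to fail:

- Step 7. The α-lithiation of 14 may be incomplete, the allylic aldehyde 13 may enolise and lose its configuration, or the cyclodehydration may stall at the keto aldehyde stage. Fallback, setting out from 13: Corey–Seebach addition of 2-lithio-2-ethyl-1,3-dithiane (n-BuLi, THF) gives the dithiane carbinol F1. Hydrolysis of the dithiane (MeI, CaCO3, aq. MeCN) gives the α-hydroxy ethyl ketone acetal F2. Mild aqueous acid then unmasks keto aldehyde 16, which is cyclised and dehydrated with pyrrolidinium acetate to rejoin the route at 17.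

- Step 8. The oxyphosphonium intermediate of the hindered α-ketol may eliminate or react too slowly, or the product may partly epimerise. Fallback, setting out from 17: the alcohol is converted into the isolable α-keto triflate F3 (Tf2O, 2,6-lutidine, CH2Cl2, −78 °C). This is displaced with cesium 3-methylbutanoate (from 18 and Cs2CO3; 18-crown-6, toluene) with inversion, rejoining the route at 19.

- Step 14. Hydrogen abstraction from a methyl group of the prenyl unit may compete and give the isomeric secondary hydroperoxide, and the product may decompose on prolonged irradiation. Fallback, setting out from 22, with the hydroperoxide brought in as a building block: Dess–Martin oxidation gives the allyl diketone F4, and DABCO (cat.) moves the alkene into conjugation to give the (E)-propenyl ketone F5. Separately, 2-methylbut-3-en-2-ol is converted with H2O2/H2SO4 into 2-hydroperoxy-2-methylbut-3-ene F6 and capped with 2-methoxypropene (PPTS) as the peroxyketal 2-[(2-methoxypropan-2-yl)peroxy]-2-methylbut-3-ene F7. Cross-metathesis of F5 with F7 (second-generation Hoveyda–Grubbs catalyst, CH2Cl2, 40 °C) gives the protected peroxide F8, and AcOH/THF/H2O releases the hydroperoxide, arriving at 26.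

**Further compounds**

F1 | step 7 | (1R,2S,4R)-4-[(tert-butyldiphenylsilyl)oxy]-2-(2,2-diethoxyethyl)-1-(2-ethyl-1,3-dithian-2-yl)-3-methylidenehept-6-en-1-ol | CCC1(SCCCS1)[C@H](O)[C@@H](CC(OCC)OCC)C(=C)[C@H](O[Si](c2ccccc2)(c3ccccc3)C(C)(C)C)CC=C
F2 | step 7 | (4R,5S,7R)-7-[(tert-butyldiphenylsilyl)oxy]-5-(2,2-diethoxyethyl)-4-hydroxy-6-methylidenedec-9-en-3-one | CCC(=O)[C@H](O)[C@@H](CC(OCC)OCC)C(=C)[C@H](O[Si](c1ccccc1)(c2ccccc2)C(C)(C)C)CC=C
F3 | step 8 | (1R,6S)-6-{(3R)-3-[(tert-butyldiphenylsilyl)oxy]hexa-1,5-dien-2-yl}-3-methyl-2-oxocyclohex-3-en-1-yl trifluoromethanesulfonate | O=S(=O)(O[C@H]1C(=O)C(C)=CC[C@H]1C(=C)[C@H](O[Si](c2ccccc2)(c3ccccc3)C(C)(C)C)CC=C)C(F)(F)F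
F4 | step 14 | (1S,3S,4R,6S)-4-[(2S)-2-(but-3-enoyl)oxiran-2-yl]-1-methyl-2-oxo-7-oxabicyclo[4.1.0]heptan-3-yl 3-methylbutanoate | CC(C)CC(=O)O[C@@H]1C(=O)[C@@]2(C)O[C@H]2C[C@H]1[C@@]1(C(=O)CC=C)CO1
F5 | step 14 | (1S,3S,4R,6S)-4-{(2S)-2-[(2E)-but-2-enoyl]oxiran-2-yl}-1-methyl-2-oxo-7-oxabicyclo[4.1.0]heptan-3-yl 3-methylbutanoate | CC(C)CC(=O)O[C@@H]1C(=O)[C@@]2(C)O[C@H]2C[C@H]1[C@@]1(C(=O)/C=C/C)CO1
F6 | step 14 | 2-hydroperoxy-2-methylbut-3-ene | C=CC(C)(C)OO
F7 | step 14 | 2-[(2-methoxypropan-2-yl)peroxy]-2-methylbut-3-ene | C=CC(C)(C)OOC(C)(C)OC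
F8 | step 14 | (1S,3S,4R,6S)-4-{(2S)-2-[(2E)-4-[(2-methoxypropan-2-yl)peroxy]-4-methylpent-2-enoyl]oxiran-2-yl}-1-methyl-2-oxo-7-oxabicyclo[4.1.0]heptan-3-yl 3-methylbutanoate | CC(C)CC(=O)O[C@@H]1C(=O)[C@@]2(C)O[C@H]2C[C@H]1[C@@]1(C(=O)/C=C/C(C)(C)OOC(C)(C)OC)CO1
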